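Ring A is disconnected at C8–C8a: with pyranone A stripped away, these two carbons are the carbonyl and the carbinol of an α‑hydroxy ketone. A single carbene‑catalysed crossed benzoin forms that bond, closes the six‑membered carbocycle and sets C8. It exploits the fact that O5 and O7 are already tied cis into the benzodioxepine on chromone B, which holds the C8 formyl and the C4a–C8a oxoethyl arm together. The precursor, a cis‑4‑formyl‑2‑(2‑oxoethyl)‑3‑silyloxy benzodioxepine, is assembled on the rigid 1,6‑anhydroglucose chair, where O2 and O4 are syn‑diaxial, and is unmasked by reductive ring fragmentation. Acylketene annulation and desilylation finish the target.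

Key step: step 14

Remark: C4a–C8a are ring A locants of the target and primed locants belong to chromone B; sugar locants are used up to 22 (glucose C1–C6 become C8, C7, C6, C5, C4a, C8a); the anomeric centre of 17–19 and the new centres of non‑isolated 27 and of F5 are left undefined because they are destroyed later.

Step 1
Reactants: 1 1-(5-bromo-4-fluoro-2-hydroxyphenyl)ethanone; 2 ethyl 3-phenylpropanoate
Product: 3 1-(5-bromo-4-fluoro-2-hydroxyphenyl)-5-phenylpentane-1,3-dione
Conditions: LiN(SiMe3)2 (3.3 equiv), THF, −78 → 0 °C; aq. HCl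
Reagents that add atoms: none
Why: Crossed Claisen condensation in which the enolate of the phenoxide-bearing methyl ketone acylates with the ester and the diketonate that forms shields the product from further attack.

Step 2
Reactants: 3 1-(5-bromo-4-fluoro-2-hydroxyphenyl)-5-phenylpentane-1,3-dione
Product: 4 6-bromo-7-fluoro-2-(2-phenylethyl)-4H-chromen-4-one (chromone B)
Conditions: H2SO4 (cat.), AcOH, 100 °C
Reagents that add atoms: none
Why: Acid-catalysed cyclodehydration of an o-hydroxyaryl 1,3-diketone, the standard closing stage of a 2-alkylchromone synthesis, in which the phenol adds to the enolised diketone and water is lost.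

Step 3
Reactants: 5 2,2,6-trimethyl-4H-1,3-dioxin-4-one; 6 4-methoxybenzyl bromide
Product: 8 6-[2-(4-methoxyphenyl)ethyl]-2,2-dimethyl-4H-1,3-dioxin-4-one, via lithium dioxinone dienolate 7 (not isolated)
Conditions: LiN(i-Pr)2, THF, −78 °C; then 6, DMPU, −78 → −40 °C
Reagents that add atoms: none
Why: γ-Alkylation of the vinylogous lithium dienolate of the dioxinone with a reactive benzylic bromide, a known way to extend the 6-methyl group.

Step 4
Reactants: 9 D-glucal
Product: 11 1,6-anhydro-2-deoxy-2-iodo-β-D-glucopyranose, via 6-O-tributylstannyl-D-glucal 10 (not isolated)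
Conditions: (Bu3Sn)2O, 3 Å MS, MeCN, reflux; then I2, 0 °C → rt
Reagents that add atoms: iodine, [I][I]
Why: Iodocyclisation (intramolecular iodoetherification) of the glycal, in which the tin alkoxide at O6 opens the iodonium ion at C1 trans-diaxially, placing iodine on the lower face of C2 and the anhydro bridge on the upper face.

Step 5
Reactants: 11 1,6-anhydro-2-deoxy-2-iodo-β-D-glucopyranose; 4 chromone B
Product: 13 1,6:2,3-dianhydro-4-O-[6-bromo-4-oxo-2-(2-phenylethyl)-4H-chromen-7-yl]-β-D-mannopyranose, via sodium 1,6:2,3-dianhydro-β-D-mannopyranos-4-olate 12 (not isolated)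
Conditions: NaH (2.0 equiv), DMF, 0 °C → rt; then 4, 0 → 40 °C
Reagents that add atoms: none
Why: Intramolecular Williamson epoxide closure (O3 displaces the anti-periplanar axial iodide with inversion at C2) followed by nucleophilic aromatic substitution (SNAr), in which the only remaining alkoxide, O4, attacks C7′ para to the chromone carbonyl and fluoride leaves, so C3 and C4 keep their configuration and O4 is joined to C7′ without ambiguity.

Step 6
Reactants: 13 aryl ether epoxide
Product: 14 1,6-anhydro-4-O-[6-bromo-4-oxo-2-(2-phenylethyl)-4H-chromen-7-yl]-β-D-glucopyranose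
Conditions: H2SO4 (0.2 M), 1,4-dioxane/H2O, 80 °C
Reagents that add atoms: water, O
Why: Acid-catalysed epoxide hydrolysis under the Fürst–Plattner rule, in which water opens the rigid epoxide trans-diaxially at C2 with inversion and so restores the gluco configuration with an axial O2–H on the same face as the O4 aryl ether.

Step 7
Reactants: 14 4-O-aryl-1,6-anhydroglucose
Product: 15 1,6-anhydro-2,4-O-[4-oxo-2-(2-phenylethyl)-4H-chromene-6,7-diyl]-β-D-glucopyranose (O2 on C6′, O4 on C7′, 3-OH free)
Conditions: Pd(OAc)2 (5 mol%), 2-(di-tert-butylphosphino)-1,1′-binaphthyl (6 mol%), Cs2CO3, toluene, 80 °C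
Reagents that add atoms: none
Why: Intramolecular palladium-catalysed C–O coupling (Buchwald–Hartwig etherification) of the aryl bromide with the syn-diaxial secondary O2–H, which closes the seven-membered dioxepine with retention at C2 while the O3–H on the opposite face cannot reach the metal and needs no protection.

Step 8
Reactants: 15 anhydro-bridged benzodioxepine
Product: 16 3-O-tert-butyldimethylsilyl ether of 15
Conditions: TBSOTf, 2,6-lutidine, CH2Cl2, 0 °C
Reagents that add atoms: tert-butyldimethylsilyl trifluoromethanesulfonate, CC(C)(C)[Si](C)(C)OS(=O)(=O)C(F)(F)F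
Why: Silylation of the one remaining hindered axial hydroxyl with a silyl triflate and a hindered pyridine base, giving the ether that later stops O6 from closing a lactol onto the C8a aldehyde.

Step 9
Reactants: 16 silylated anhydro sugar
Product: 18 phenyl 3-O-TBS-2,4-O-[4-oxo-2-(2-phenylethyl)-4H-chromene-6,7-diyl]-1-thio-D-glucopyranoside (6-OH free), via 6-O-trimethylsilyl thioglycoside 17 (not isolated)
Conditions: PhSSiMe3, ZnI2, CH2Cl2, rt; then K2CO3 (cat.), MeOH, 0 °C
Reagents that add atoms: (phenylthio)trimethylsilane, C[Si](C)(C)Sc1ccccc1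
Why: Lewis-acid-mediated thiolysis of the 1,6-anhydro acetal, in which ZnI2 activates O6, the thiosilane captures the oxocarbenium ion and O6 leaves as a silyl ether that mild methanolysis frees, an opening that is irreversible where methanolysis of this locked chair would not be.

Step 10
Reactants: 18 thioglycoside with free 6-OH
Product: 19 phenyl 6-deoxy-6-iodo-3-O-TBS-2,4-O-[4-oxo-2-(2-phenylethyl)-4H-chromene-6,7-diyl]-1-thio-D-glucopyranoside
Conditions: PPh3, I2, imidazole, toluene/MeCN, rt → 50 °C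
Reagents that add atoms: iodine, [I][I]
Why: Appel-type iodination of the single primary alcohol by SN2 displacement at C6 of its oxyphosphonium salt.

Step 11
Reactants: 19 6-iodo thioglycoside
Product: 20 5,6-dideoxy-3-O-TBS-2,4-O-[4-oxo-2-(2-phenylethyl)-4H-chromene-6,7-diyl]-D-xylo-hex-5-enose (cis-2-formyl-4-vinyl benzodioxepine)
Conditions: Zn dust (activated), THF/H2O 4:1, sonication, 40 °C
Reagents that add atoms: none
Why: Zinc-mediated reductive fragmentation of a 6-iodo glycoside (Bernet–Vasella reaction), in which zinc inserts into C6–I, β-elimination breaks C5–O5 and the hemithioacetal at C1 collapses to the aldehyde, removing the ring oxygen without touching C2–C4.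

Step 12
Reactants: 20 enal
Product: 22 5-deoxy-3-O-TBS-2,4-O-[4-oxo-2-(2-phenylethyl)-4H-chromene-6,7-diyl]-D-xylo-hexitol (1,6-diol), via bis(9-borabicyclononyl) adduct 21 (not isolated)
Conditions: 9-BBN, THF, 0 °C → rt; then pH 7 phosphate buffer, 30% H2O2, 0 °C → rt
Reagents that add atoms: hydrogen peroxide, OO
Why: Anti-Markovnikov hydroboration of the terminal alkene with a bulky dialkylborane, which also reduces the aldehyde, followed by buffered peroxide oxidation of the C–B bond, so that C5 becomes CH2 and no stereocentre is formed.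

Step 13
Reactants: 22 1,6-diol
Product: 23 5-deoxy-3-O-TBS-2,4-O-[4-oxo-2-(2-phenylethyl)-4H-chromene-6,7-diyl]-D-xylo-hexodialdose (cis-4-formyl-2-(2-oxoethyl)-3-silyloxy benzodioxepine fused to chromone B)
Conditions: Dess–Martin periodinane, CH2Cl2, 0 °C → rt; used at once
Reagents that add atoms: none
Why: Dess–Martin oxidation of both primary alcohols under near-neutral conditions that should neither epimerise the α-aryloxy centre C7 nor expel the β-aryloxy group.

Step 14
Reactants: 23 dialdehyde
Product: 24 bridged ring A acyloin (C8a ketone, C8 hydroxyl trans to O7, O6 silyl)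
Conditions: (5aS,10bR)-2-(pentafluorophenyl)-5a,10b-dihydro-4H,6H-indeno[2,1-b][1,2,4]triazolo[4,3-d][1,4]oxazin-2-ium tetrafluoroborate (20 mol%), i-Pr2NEt (20 mol%), 4 Å MS, toluene (0.02 M), rt
Reagents that add atoms: none
Why: The carbene freed from the triazolium salt adds to the unbranched C8a formyl group, proton transfer gives the Breslow enaminol (an acyl anion equivalent), its C8a attacks the α-aryloxy C8 formyl carbon, and loss of the carbene leaves the C8a ketone beside the C8 carbinol. The closest known reaction type is the N-heterocyclic-carbene-catalysed intramolecular crossed benzoin cyclisation of 1,6-dialdehydes to six-membered α-hydroxy ketones, known for sugar-derived dialdehydes that give inososes. Ring A closes in a 6-exo-trig mode (C8a onto the C8 carbonyl, whose oxygen stays outside the ring), which is possible only because the two arms are cis on the dioxepine. The new centre C8 is under catalyst control: the aminoindanol backbone must steer the enaminol to the aldehyde face that puts O8 trans to O7, a sense the substrate supports when C8=O lies anti to the C7–O dipole but opposes through the axial O6 silyl ether, so the antipodal salt is the direct cross-check. The step needs donor/acceptor chemoselectivity, secured because the ring-bound α-branched C8 aldehyde forms its enaminol far more slowly than the CH2-bound aldehyde, and it needs the β-aryloxy aldehyde to survive, secured by a catalytic weak amine base and high dilution.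

Step 15
Reactants: 24 acyloin
Product: 25 8-O-trimethylsilyl ether of the C8a trimethylsilyl enol ether (C4a=C8a)
Conditions: Me3SiOTf (3 equiv), Et3N (5 equiv), CH2Cl2, −40 → 0 °C; used crude
Reagents that add atoms: trimethylsilyl trifluoromethanesulfonate, C[Si](C)(C)OS(=O)(=O)C(F)(F)F
Why: Silyl triflate/amine soft enolisation with concurrent O-silylation, in which the ketone enolises toward C4a because its axial hydrogen overlaps with the carbonyl whereas the equatorial H8 does not, and the C8 hydroxyl is capped in the same operation.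

Step 16
Reactants: 25 bis-silyl enol ether; 8 aryl-ethyl dioxinone
Product: 28 6-O-tert-butyldimethylsilyl-4′-methoxyaquisinenone G, via acylketene 26 (not isolated), via silyloxy-dihydropyranone cycloadduct 27 (not isolated)
Conditions: 8 (3 equiv), toluene, 110 °C; then CF3CO2H, wet CH2Cl2, 0 °C
Reagents that add atoms: none
Why: Thermal retro-[4+2] of the dioxinone releases an acylketene that adds to the electron-rich enol ether in a hetero-Diels–Alder sense (ketene carbon to C4a, acyl oxygen to C8a), and acid then eliminates silanol to aromatise the 4-pyranone and frees the C8 hydroxyl.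

Step 17
Reactants: 28 6-O-silyl ether
Product: 29 (+)-4′-methoxyaquisinenone G
Conditions: HF·pyridine, pyridine, THF, 0 °C → rt
Reagents that add atoms: none
Why: Fluoride-mediated desilylation of the secondary silyl ether under buffered conditions that should leave both chromones, the aryl ethers and the four stereocentres untouched.

Compound list
1 | 1-(5-bromo-4-fluoro-2-hydroxyphenyl)ethanone | CC(=O)c1cc(Br)c(F)cc1O | starting material
2 | ethyl 3-phenylpropanoate | CCOC(=O)CCc1ccccc1 | starting material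
3 | 1-(5-bromo-4-fluoro-2-hydroxyphenyl)-5-phenylpentane-1,3-dione | O=C(CCc1ccccc1)CC(=O)c1cc(Br)c(F)cc1O | intermediate
4 | 6-bromo-7-fluoro-2-(2-phenylethyl)-4H-chromen-4-one (chromone B) | O=c1cc(CCc2ccccc2)oc2cc(F)c(Br)cc12 | intermediate
5 | 2,2,6-trimethyl-4H-1,3-dioxin-4-one | CC1=CC(=O)OC(C)(C)O1 | starting material
6 | 4-methoxybenzyl bromide | COc1ccc(CBr)cc1 | starting material
7 | lithium 2,2-dimethyl-6-methylidene-1,3-dioxin-4-olate (dienolate of 5) | [Li]OC1=CC(=C)OC(C)(C)O1 | intermediate
8 | 6-[2-(4-methoxyphenyl)ethyl]-2,2-dimethyl-4H-1,3-dioxin-4-one | COc1ccc(CCC2=CC(=O)OC(C)(C)O2)cc1 | intermediate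
9 | D-glucal | OC[C@H]1OC=C[C@@H](O)[C@@H]1O | starting material
10 | 6-O-tributylstannyl-D-glucal | CCCC[Sn](CCCC)(CCCC)OC[C@H]1OC=C[C@@H](O)[C@@H]1O | intermediate
11 | 1,6-anhydro-2-deoxy-2-iodo-β-D-glucopyranose | O1C[C@H]2O[C@@H]1[C@H](I)[C@@H](O)[C@@H]2O | intermediate
12 | sodium 1,6:2,3-dianhydro-β-D-mannopyranos-4-olate | O1C[C@H]2O[C@@H]1[C@H]3O[C@H]3[C@@H]2[O-].[Na+] | intermediate
13 | 1,6:2,3-dianhydro-4-O-[6-bromo-4-oxo-2-(2-phenylethyl)-4H-chromen-7-yl]-β-D-mannopyranose | O1C[C@H]2O[C@@H]1[C@H]3O[C@H]3[C@@H]2Oc4cc5oc(CCc6ccccc6)cc(=O)c5cc4Br | intermediate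
14 | 1,6-anhydro-4-O-[6-bromo-4-oxo-2-(2-phenylethyl)-4H-chromen-7-yl]-β-D-glucopyranose | O1C[C@H]2O[C@@H]1[C@H](O)[C@@H](O)[C@@H]2Oc4cc5oc(CCc6ccccc6)cc(=O)c5cc4Br | intermediate
15 | 1,6-anhydro-2,4-O-[4-oxo-2-(2-phenylethyl)-4H-chromene-6,7-diyl]-β-D-glucopyranose (O2 on C6′, O4 on C7′) | O1C[C@H]2O[C@@H]1[C@H](Oc3cc4c(=O)cc(CCc5ccccc5)oc4cc3O6)[C@@H](O)[C@@H]26 | intermediate
16 | 3-O-tert-butyldimethylsilyl ether of 15 | O1C[C@H]2O[C@@H]1[C@H](Oc3cc4c(=O)cc(CCc5ccccc5)oc4cc3O6)[C@@H](O[Si](C)(C)C(C)(C)C)[C@@H]26 | intermediate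
17 | phenyl 3-O-TBS-2,4-O-[4-oxo-2-(2-phenylethyl)-4H-chromene-6,7-diyl]-1-thio-6-O-trimethylsilyl-D-glucopyranoside (anomers) | C[Si](C)(C)OC[C@H]1OC(Sc2ccccc2)[C@H](Oc3cc4c(=O)cc(CCc5ccccc5)oc4cc3O6)[C@@H](O[Si](C)(C)C(C)(C)C)[C@@H]16 | intermediate
18 | phenyl 3-O-TBS-2,4-O-[4-oxo-2-(2-phenylethyl)-4H-chromene-6,7-diyl]-1-thio-D-glucopyranoside (anomers) | OC[C@H]1OC(Sc2ccccc2)[C@H](Oc3cc4c(=O)cc(CCc5ccccc5)oc4cc3O6)[C@@H](O[Si](C)(C)C(C)(C)C)[C@@H]16 | intermediate
19 | phenyl 6-deoxy-6-iodo-3-O-TBS-2,4-O-[4-oxo-2-(2-phenylethyl)-4H-chromene-6,7-diyl]-1-thio-D-glucopyranoside (anomers) | IC[C@H]1OC(Sc2ccccc2)[C@H](Oc3cc4c(=O)cc(CCc5ccccc5)oc4cc3O6)[C@@H](O[Si](C)(C)C(C)(C)C)[C@@H]16 | intermediate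
20 | 5,6-dideoxy-3-O-TBS-2,4-O-[4-oxo-2-(2-phenylethyl)-4H-chromene-6,7-diyl]-D-xylo-hex-5-enose | O=C[C@@H]1Oc2cc3c(=O)cc(CCc4ccccc4)oc3cc2O[C@H](C=C)[C@@H]1O[Si](C)(C)C(C)(C)C | intermediate
21 | 1-O,6-C-bis(9-borabicyclo[3.3.1]nonan-9-yl) adduct of 20 (C1 borinate, C6 alkylborane) | C1CC2CCCC(C1)B2OC[C@@H]1Oc2cc3c(=O)cc(CCc4ccccc4)oc3cc2O[C@H](CCB2C3CCCC2CCC3)[C@@H]1O[Si](C)(C)C(C)(C)C | intermediate
22 | 5-deoxy-3-O-TBS-2,4-O-[4-oxo-2-(2-phenylethyl)-4H-chromene-6,7-diyl]-D-xylo-hexitol | OC[C@@H]1Oc2cc3c(=O)cc(CCc4ccccc4)oc3cc2O[C@H](CCO)[C@@H]1O[Si](C)(C)C(C)(C)C | intermediate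
23 | 5-deoxy-3-O-TBS-2,4-O-[4-oxo-2-(2-phenylethyl)-4H-chromene-6,7-diyl]-D-xylo-hexodialdose (key-step precursor) | O=C[C@@H]1Oc2cc3c(=O)cc(CCc4ccccc4)oc3cc2O[C@H](CC=O)[C@@H]1O[Si](C)(C)C(C)(C)C | intermediate
24 | bridged ring A acyloin: C8a ketone, C8 hydroxyl trans to O7, 6-O-TBS, O5/O7 joined to C7′/C6′ of chromone B (key-step product) | C1C(=O)[C@@H](O)[C@@H]2Oc3cc4c(=O)cc(CCc5ccccc5)oc4cc3O[C@H]1[C@@H]2O[Si](C)(C)C(C)(C)C | intermediate
25 | 8-O-trimethylsilyl C8a trimethylsilyl enol ether of 24 (C4a=C8a) | C1=C(O[Si](C)(C)C)[C@@H](O[Si](C)(C)C)[C@@H]2Oc3cc4c(=O)cc(CCc5ccccc5)oc4cc3O[C@H]1[C@@H]2O[Si](C)(C)C(C)(C)C | intermediate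
26 | 5-(4-methoxyphenyl)-3-oxopent-1-en-1-one (acylketene) | COc1ccc(CCC(=O)C=C=O)cc1 | intermediate
27 | 8a-trimethylsilyloxy-4a,8a-dihydro cycloadduct (2-silyloxy-2,3-dihydro-4-pyranone; C4a and C8a undefined) | COc1ccc(CCC2=CC(=O)C3C(O2)(O[Si](C)(C)C)[C@@H](O[Si](C)(C)C)[C@@H]4Oc5cc6c(=O)cc(CCc7ccccc7)oc6cc5O[C@H]3[C@@H]4O[Si](C)(C)C(C)(C)C)cc1 | intermediate
28 | 6-O-tert-butyldimethylsilyl-4′-methoxyaquisinenone G | COc1ccc(CCc2cc(=O)c3c(o2)[C@@H](O)[C@@H]2Oc4cc5c(=O)cc(CCc6ccccc6)oc5cc4O[C@H]3[C@@H]2O[Si](C)(C)C(C)(C)C)cc1 | intermediate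
29 | (+)-4′-methoxyaquisinenone G, (5R,6S,7R,8S) | COc1ccc(CCc2cc(=O)c3c(o2)[C@@H](O)[C@@H]2Oc4cc5c(=O)cc(CCc6ccccc6)oc5cc4O[C@H]3[C@@H]2O)cc1 | target

Total step count: 17. Longest linear sequence: 15 steps (steps 1, 2 and 5–17, from 1 to 29); the sugar line from 9 is 14 steps.

Steps most likely to fail

Step 14. The acyl anion equivalent may be delivered to the wrong face of the C8 formyl group, giving low or inverted selectivity at C8, because hydrogen-bonded delivery from the enaminol and the axial O6 silyl ether both favour O8 cis to O7. Fallback: catalyst control is given up and C8 is corrected by substitution. Dialdehyde 23 is cyclised with the achiral carbene from 2-(pentafluorophenyl)-6,7-dihydro-5H-pyrrolo[2,1-c][1,2,4]triazol-2-ium tetrafluoroborate under the same weak-base conditions to the substrate-preferred 8-epi-acyloin F1. A Mitsunobu reaction with chloroacetic acid (PPh3, DIAD, toluene, 0 °C) inverts C8 by SN2 next to the ketone and gives the 8-O-chloroacetyl acyloin F2 of correct configuration. Thiourea and NaHCO3 in ethanol remove the chloroacetyl group without a base strong enough for β-elimination and return the route at 24.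

Step 16. The acylketene may be lost to dimerisation, or the hindered enol ether may be desilylated or may expel the C5 aryloxide at 110 °C before the C4a–C4 bond forms. Fallback: the pyranone is built stepwise at low temperature from 24. TESOTf and 2,6-lutidine give the 8-O-triethylsilyl acyloin F3. Its dibutylboron enolate (Bu2BOTf, i-Pr2NEt, CH2Cl2, −78 °C, enolisation toward C4a) undergoes aldol addition to 5-(4-methoxyphenyl)pent-2-ynal F4, made from commercial 1-(but-3-yn-1-yl)-4-methoxybenzene with n-BuLi and DMF, to give the propargylic aldol F5. Dess–Martin oxidation gives the 2-alkynoyl ketone F6, whose enol oxygen closes onto the alkyne (6-endo-dig oxa-Michael addition, Et2NH cat., EtOH, rt) to give the bis-silylated pyranone F7. HF·pyridine removes both silyl groups and returns the route at 29.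

Step 7. β-Hydride elimination from the palladium alkoxide or protodebromination may outrun C–O reductive elimination at the secondary alcohol. Fallback: the polarity of the second ether bond is reversed, starting from epoxide 13. Miyaura borylation (B2pin2, PdCl2(dppf) with dppf = 1,1′-bis(diphenylphosphino)ferrocene, KOAc, dioxane, 80 °C) gives the aryl pinacol boronate F8. NaBO3·4H2O in THF/H2O oxidises it to the phenol epoxide F9 with the epoxide intact. Cs2CO3 in DMF at 80 °C then lets the phenoxide open the epoxide at C2 trans-diaxially, the regiochemistry water follows in step 6, which gives 15 directly and bypasses 14.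

Further compounds
F1 | step 14 | 8-epi-acyloin (C8 hydroxyl cis to O7) | C1C(=O)[C@H](O)[C@@H]2Oc3cc4c(=O)cc(CCc5ccccc5)oc4cc3O[C@H]1[C@@H]2O[Si](C)(C)C(C)(C)C
F2 | step 14 | 8-O-chloroacetyl acyloin (C8 as in 24) | C1C(=O)[C@@H](OC(=O)CCl)[C@@H]2Oc3cc4c(=O)cc(CCc5ccccc5)oc4cc3O[C@H]1[C@@H]2O[Si](C)(C)C(C)(C)C
F3 | step 16 | 8-O-triethylsilyl acyloin | C1C(=O)[C@@H](O[Si](CC)(CC)CC)[C@@H]2Oc3cc4c(=O)cc(CCc5ccccc5)oc4cc3O[C@H]1[C@@H]2O[Si](C)(C)C(C)(C)C
F4 | step 16 | 5-(4-methoxyphenyl)pent-2-ynal | COc1ccc(CCC#CC=O)cc1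
F5 | step 16 | propargylic aldol at C4a (carbinol and C4a undefined) | COc1ccc(CCC#CC(O)C2C(=O)[C@@H](O[Si](CC)(CC)CC)[C@@H]3Oc4cc5c(=O)cc(CCc6ccccc6)oc5cc4O[C@H]2[C@@H]3O[Si](C)(C)C(C)(C)C)cc1
F6 | step 16 | 2-alkynoyl ketone (C4a undefined, enolisable) | COc1ccc(CCC#CC(=O)C2C(=O)[C@@H](O[Si](CC)(CC)CC)[C@@H]3Oc4cc5c(=O)cc(CCc6ccccc6)oc5cc4O[C@H]2[C@@H]3O[Si](C)(C)C(C)(C)C)cc1
F7 | step 16 | 6-O-TBS-8-O-triethylsilyl-4′-methoxyaquisinenone G | COc1ccc(CCc2cc(=O)c3c(o2)[C@@H](O[Si](CC)(CC)CC)[C@@H]2Oc4cc5c(=O)cc(CCc6ccccc6)oc5cc4O[C@H]3[C@@H]2O[Si](C)(C)C(C)(C)C)cc1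
F8 | step 7 | aryl pinacol boronate of epoxide 13 (Bpin in place of Br) | O1C[C@H]2O[C@@H]1[C@H]3O[C@H]3[C@@H]2Oc4cc5oc(CCc6ccccc6)cc(=O)c5cc4B7OC(C)(C)C(C)(C)O7
F9 | step 7 | phenol epoxide (6′-OH in place of Br) | O1C[C@H]2O[C@@H]1[C@H]3O[C@H]3[C@@H]2Oc4cc5oc(CCc6ccccc6)cc(=O)c5cc4O
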